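- The target arises when dissolved substrate meets partner, and in this flask both reach the solution from solids, so I reckoned the target through one dissolved concentration.

solid substrate 21 mM; protic impurity 1.05 mM; solid reagent 42.0 mM; time 15 h

- how much target and solid product and idle adduct together there is at 15 h, in percent of the solid substrate charged
- concentration of dissolved substrate in solution at 15 h, in percent of saturation

- what is said of target includes solid product and idle adduct
- solid substrate, solid product, solid reagent is a solid; its amount is given per volume of the solution
- at the start none of the solid substrate is in solution
- at the start none of the solid reagent is in solution
- dissolved substrate means what is dissolved; the solid is not counted in it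
- run time (flask): 15 h

    solid substrate ⇌ dissolved substrate, rate k1*(cs1 - [dissolved substrate]) while solid is left; crystals form when [dissolved substrate] > cs1 (cs1 = 9.2 mM, k1 = 0.0416 /h)
    dissolved substrate + partner → target (k2 = 426 /M/h)
    partner → side product (k3 = 10.0 /h)
    solid product ⇌ target, rate k4*(cs4 - [target]) while solid is left; crystals form when [target] > cs4 (cs4 = 7.5 mM, k4 = 3.54 /h)
    solid substrate + protic impurity → quenched substrate (k5 = 1280 /M/h)
    solid reagent ⇌ partner, rate k6*(cs6 - [partner]) while solid is left; crystals form when [partner] > cs6 (cs6 = 8.5 mM, k6 = 0.0865 /h)
    partner + target ⇌ idle adduct, settled at all times (K7 = 17 /M)

- Partner's half-life against side product, 0.0693 h, was far shorter than the run, so I held c(partner) quasi-steady at 0.0735 mM, which made the capture of dissolved substrate pseudo-first-order with constant 0.0313 /h.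
- I folded the givens into a capture number, the constant of that capture over the dissolution coefficient of the solid substrate: 0.753.
- Dissolution could deliver at most 5.74 mM, less than the 20.0 mM of solid substrate that the protic impurity could leave, so the rate stayed linear and integrated in closed form.
- While c(partner) held at that level, the capture number set a plateau at 57.0% of saturation, but one number was not enough: the approach constant 0.0729 /h times the run gave 1.09, and that second number brought me to 37.9%.
- Integrating the capture gave 0.967 mM of target, below its solubility, which is a yield of 4.60%.
- The forecast stood at 4.1% and 38.8%, its yield lower than mine, and it shared my ground: “Partner is quasi-steady”.
- The flask gave 4.17% and 38.8%.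
- At 15.0 h the flask made dissolved substrate 2.44 times as fast as it used it up, each step taken net, down from 4.59 at 7.50 h, while the capture number and that saturation reading give 2.09 for the same ratio. The capture number holds no charge of solid substrate, so I carried it to a second flask with 5.2 mM, where my target gives 18.6% against a reading of 16.7%; but there the 5.74 mM that dissolution could deliver at most was more than the 4.15 mM of solid substrate that the protic impurity could leave, and that flask's solid substrate stood at 0%.

The constants used here are invented; no experiment stands behind them.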